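**The question.** I wanted to know how much product the flask held at 40 h, how clean it was, and whether the exchange between the two substrates kept up.

- oak: left-handed substrate 0.60 M; right-handed substrate 0.60 M; coupling partner 1.2 M; free catalyst 60 mM; racemization catalyst 60 mM; run made earlier
- flask: left-handed substrate 0.30 M; coupling partner 1.20 M; free catalyst 60 mM; racemization catalyst 60 mM; right-handed substrate 0.30 M; time 40 h

oak run (percent of the left-handed substrate and right-handed substrate together charged)

| time / h | left-handed product / % | right-handed product / % | left-handed substrate / % |
|---|---|---|---|
| 0.333 | 10 | 0 | 37 |
| 0.500 | 16 | 1 | 37 |
| 0.667 | 19 | 3 | 32 |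
| 1.00 | 23 | 2 | 29 |
| 1.50 | 29 | 2 | 21 |
| 2.50 | 39 | 3 | 12 |
| 4.00 | 48 | 2 | 11 |

(standard deviation of a reading: 1.5 percentage points)

* left-handed product and right-handed product together, in percent of the left-handed substrate and right-handed substrate charged together, at 40 h
* excess of left-handed product over right-handed product in the product at 40 h
* whether the exchange between left-handed substrate and right-handed substrate keeps pace with the reaction: how far the product's excess at 40 h gets from its value without exchange to its value with instant exchange (above 80% keeps pace, below 20% hardly takes part, else lags behind)

**Fast leg.** The flask had the oak run's partner and catalyst concentrations, so I took the oak pace for left-handed substrate: from a fraction 0.5 of the charge to 29% at 1.00 h, a lifetime of 1.84 h. I therefore drew left-handed product in the flask rising steeply and bending at about 3.68 h, a little short of a fraction 0.5 of the charge.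

**Slow leg.** Past that knee, the curve climbs as right-handed substrate crosses over. Without crossing, left-handed product plus left-handed substrate would hold at a fraction 0.5 of the charge in the oak run. Its last two readings average 55.0%, so 5.00% had crossed by about 3.25 h, against a gap between the substrates of 31.0%. That gives 20.1 h as the drain time, the time in which crossing shrinks right-handed substrate by a factor e, a pseudo-first-order loss. It is about ten times the lifetime, so crossing paces the climb. One standard deviation on the crossed amount stretches it to 28.8 h.

**My reckoning.** Over 40 h, these two drain times leave 6.83% to 12.5% of the charge as right-handed substrate, so I expected about 93.2% to 87.5% product. The share crossed, 86.3% to 75.1%, straddles 80%, so I left the pace open. I made no reckoning of the excess.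

**The forecast.** It said 96%, 89% and keeps pace, on the reading “so exchange is about 0.2 h⁻¹”.

    coupling partner + free catalyst + right-handed substrate → free catalyst + right-handed product (k = 0.00187 /M²/min)
    coupling partner → decomposition product (k = 8.72 × 10⁻⁷ /min)
    left-handed substrate + racemization catalyst ⇌ right-handed substrate + racemization catalyst, rate k3*[racemization catalyst]*[left-handed substrate] forward; the back reaction follows from the equilibrium constant (k = 0.00994 /M/min)
    coupling partner + free catalyst + left-handed substrate → free catalyst + left-handed product (k = 0.176 /M²/min)
    free catalyst → spent catalyst (k = 4.96 × 10⁻⁴ /min)

**The flask.** It gave 83.9% at an excess of 90.0%, and the exchange lags behind, getting 63% of the way. In the flask, right-handed substrate fell from a fraction 0.5 of the charge to 13.2% at 40.0 h, a drain time of 30.1 h. The neighbour flask held 0.24 M of racemization catalyst and ended with 96.6% product and 2.07% right-handed substrate, a drain time counted the same way of 12.6 h.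

The numbers in the tables were generated by integration with made-up constants, and the scatter is random.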